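The earlier runs and the new flask are simulated from invented constants; noise was put on by code.

The vessel is closed, stirred and isothermal, and the meeting had these charges and readings before it.

in all of them: starting complex 13 mM; incoming ligand 23.4 mM

| run | scavenger | remark | time |
|---|---|---|---|
| larch | 12 mM | run made earlier |  |
| oak | 28 mM | run made earlier |  |
| Friday's | 20.0 mM |  | 2.0 h |
| Saturday's | 29.0 mM |  | 2.0 h |
| Thursday's | 44.0 mM |  | 2.0 h |

- larch (time / min: starting complex / %, complex with two exchanged / %): 8.00: 79.0, 0.5; 20.0: 59.1, 3.0; 40.0: 38.5, 8.3; 60.0: 27.1, 14.3
- oak (time / min: starting complex / %, complex with two exchanged / %): 15.0: 65.4, 2.6; 30.0: 45.9, 6.6; 50.0: 30.9, 12.1; 60.0: 26.0, 14.3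

(scatter of a reading: 0.5 percentage points)

- the analysis behind the earlier runs scatters by 0.5 percentage points, standard deviation

* part of the starting complex that has reacted at the end, Friday's
* part of the starting complex that has reacted at the end, Saturday's
* part of the starting complex that has reacted at the end, Thursday's
* what raising the concentration of scavenger from its lowest to its highest value here does to the part of the starting complex that has reacted (changes below 5 percentage points count as none) (it falls / no change / it rises)

Minutes. The analyst reported that larch and oak, despite 12 mM against 28 mM of scavenger, both stood at 14.3% of complex with two exchanged at 60.0 min. The kineticist proposed to put the clock aside. If each exchange runs forward in proportion to [incoming ligand], dividing the second rate by the first cancels time and [incoming ligand] together, leaving s·[complex with one exchanged]/[starting complex].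

Over an interval, then, the gain in two-exchanged over the loss of starting complex is about s times the mean one-exchanged over the mean starting complex, one-exchanged being what the balance leaves. Larch's last two readings gave 0.309, and oak's, from 30.0 min to 60.0 min, gave 0.260. Their mean, 0.284, is a reading: the selectivity factor s, the second exchange's rate constant over the first's. With a fraction m of starting complex left, she wrote, the one-exchanged share is (m^s − m)/(1 − s), with no clock in it.

The forecaster committed to 87.5%, 87.5% and 87.5%, no change, arguing “so scavenger should not run out in any new run”. The kineticist's own reckoning took that 12.5% left: one-exchanged 59.9%, and second exchange over first 1.36, so the second would by then be the faster.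

The flasks gave 88.2%, 88.3% and 88.4%, no change, the change from lowest to highest scavenger being 0.17 percentage points.

    leaving ligand + incoming ligand ⇌ idle adduct, settled at all times (K = 70.0 /M)
    scavenger + leaving ligand → scavenged by-product (k = 1.10 /M/s)
    complex with one exchanged + incoming ligand ⇌ leaving ligand + complex with two exchanged (K = 6.40, k = 0.00630 /M/s)
    starting complex + incoming ligand ⇌ leaving ligand + complex with one exchanged (K = 11.0, k = 0.0230 /M/s)

The forecast held, and Friday's flask, with the least scavenger left of the three, still had 26% of its charge at the end. But Saturday's flask has not come to rest. At 2.00 h Saturday's flask holds 60.4% one-exchanged, s giving 59.6%, and one-exchanged is being made at 0.706 times the rate at which it is used up, each step taken net. At 20.0 h, Saturday's reacted part has moved to 99.7%, while one-exchanged has fallen to 26.2% and two-exchanged has risen to 73.6%. Friday's reaches 97.7% then, with its scavenger at 0%.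

Take Saturday's recipe with 52 mM of starting complex: at its 58.3% left, s gives one-exchanged 38.4% and two-exchanged 3.30%. That flask gives 38.5% and 3.20%, with free incoming ligand down to 0.209% of its charge.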